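**Plan**
- Key cut: the ring bond C1–C2 of the triketone. C1 is the enolized carbonyl carbon remote from the carbinol, and C2 is the ring carbon bearing the octadecanoyl group. This Claisen cut copies the chain-ending cyclization of the presumed polyketide biosynthesis.
- Enabling feature: the C1 carbonyl and the oxygen on C4 are 1,4-related through C6–C5 (a γ-hydroxy acid), so the open chain can be tied up as a butyrolactone. C2 is the central carbon of a 1,3-diketone (C3=O and the exocyclic C=O). The precursor is therefore an isomer of the target, (5S)-5-(3-oxoicosanoyl)oxolan-2-one.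
- Further cuts: the bond from C2 to the exocyclic carbonyl (diazoketone plus octadecanal), then C3–C2 (acid chloride plus a one-carbon diazo unit).
- Forward order: the C18 chain is joined to the preformed lactone (steps 1–3). The six-membered carbocycle arises last (step 4), and the same acyl transfer opens the lactone and frees the C4 hydroxyl, so no protecting group is needed.
- Stereochemistry: the only stereocenter (C4, S) comes from (S)-5-oxooxolane-2-carboxylic acid, the lactone acid of L-glutamic acid. Its C–O bond is never broken, and the lactone oxygen becomes the C4 hydroxyl.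

Key step: step 4

Remark on the chemistry: the target is a 2-acylcyclohexane-1,3-dione whose enol tautomers interconvert freely; the enol written in the SMILES is one of them, and the route delivers this constitution as its tautomeric equilibrium mixture.

Step 1
Reactants: 1 (2S)-5-oxooxolane-2-carboxylic acid
Product: 2 (2S)-5-oxooxolane-2-carbonyl chloride
Conditions: (COCl)2 (1.2 equiv), DMF (cat.), CH2Cl2, 0 °C → rt; evaporation
Reagents that add atoms: oxalyl chloride, ClC(=O)C(=O)Cl
Why: Acid chloride formation through the Vilsmeier-type chloroiminium species runs without base, so the lactone and the α-oxygenated stereocenter (no new stereocenter) should pass unchanged.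

Step 2
Reactants: 2 (2S)-5-oxooxolane-2-carbonyl chloride
Product: 3 (5S)-5-(2-diazoacetyl)oxolan-2-one
Conditions: Me3SiCHN2 (2 equiv, 2 M in hexanes), THF/MeCN 1:1, 0 °C → rt; evaporation, SiO2
Reagents that add atoms: trimethylsilyldiazomethane, C[Si](C)(C)C=[N+]=[N-]
Why: Acylation of a diazoalkane by an acid chloride (first stage of the Arndt–Eistert sequence) should give the diazoketone, the silyl group leaving with chloride as Me3SiCl, without any base that could form a ketene at the stereocenter.

Step 3
Reactants: 3 (5S)-5-(2-diazoacetyl)oxolan-2-one; 4 octadecanal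
Product: 5 (5S)-5-(3-oxoicosanoyl)oxolan-2-one
Conditions: SnCl2 (0.2 equiv), CH2Cl2, rt (N2 evolution); SiO2
Reagents that add atoms: none
Why: In this Roskamp reaction, extended from diazoacetates to an α-diazoketone, the diazo carbon adds to the SnCl2-activated aldehyde and a 1,2-hydride shift with loss of N2 should give the 1,3-diketone under near-neutral conditions that leave the lactone and the stereocenter alone.

Step 4
Reactants: 5 (5S)-5-(3-oxoicosanoyl)oxolan-2-one
Product: 8 (4S)-4-hydroxy-2-octadecanoylcyclohexane-1,3-dione, via potassium diketonate 6 (not isolated), via potassium triketonate 7 (not isolated)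
Conditions: KOt-Bu (1.2 equiv), THF/t-BuOH 4:1 (0.02 M), 0 °C → rt; then 1 M HCl to pH 2
Reagents that add atoms: none
Why: tert-Butoxide removes the proton between the two ketones of 5 (pKa about 9) to give diketonate 6, whose central carbon adds to the lactone carbonyl; the tetrahedral intermediate, a 7-oxabicyclo[2.2.1]heptan-1-olate, collapses by breaking the acyl–oxygen bond, and the C4 alkoxide so released is at once protonated by the new, far more acidic triketone, which leaves the stabilized triketonate 7 as the sink of the reaction. This is an intramolecular Claisen (Dieckmann-type) condensation of the kind that ends the polyketide chain in the presumed biosynthesis of 2-acylcyclohexane-1,3-diones; its closest laboratory relatives are the Lacey–Dieckmann closure to 3-acyltetramic acids and the base-mediated closure of 5,7-dioxo esters, and the acyl transfer across the butyrolactone ring has its geometric counterpart in the ring expansion of 5-(aminomethyl)butyrolactones to 5-hydroxypiperidin-2-ones. The carbocycle closes 6-exo-trig (6-(enolexo)-exo-trig) at the lactone carbonyl, and the five-membered lactone is opened in the same event. No stereocenter is created: the (S) center at C4 is carried over because only the acyl–oxygen bond of the lactone breaks, and it is shielded from enolization because its neighbouring carbonyl belongs to a delocalized mono-anion in 6 and in 7, so that removal of the C4 proton would need a dianion that this amount of alkoxide cannot make. The step needs C- over O-acylation and ring closure over intermolecular condensation: O-attack can only give enol lactones that are themselves acyl donors and revert, C-attack is made irreversible by the final proton transfer, the E ester geometry enforced by the lactone makes it a better acyl donor than an open-chain ester, and dilution disfavours the intermolecular path.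

**Compound list**
1 | (2S)-5-oxooxolane-2-carboxylic acid | O=C1CC[C@H](O1)C(=O)O | starting material
2 | (2S)-5-oxooxolane-2-carbonyl chloride | O=C1CC[C@H](O1)C(Cl)=O | intermediate
3 | (5S)-5-(2-diazoacetyl)oxolan-2-one | O=C1CC[C@H](O1)C(=O)C=[N+]=[N-] | intermediate
4 | octadecanal | CCCCCCCCCCCCCCCCCC=O | starting material
5 | (5S)-5-(3-oxoicosanoyl)oxolan-2-one | O=C1CC[C@H](O1)C(=O)CC(=O)CCCCCCCCCCCCCCCCC | intermediate
6 | potassium 1-oxo-1-[(2S)-5-oxooxolan-2-yl]icos-2-en-3-olate (potassium diketonate of 5) | [K+].O=C1CC[C@H](O1)C(=O)C=C([O-])CCCCCCCCCCCCCCCCC | intermediate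
7 | potassium (4S)-4-hydroxy-2-octadecanoyl-3-oxocyclohex-1-en-1-olate (potassium triketonate) | [K+].CCCCCCCCCCCCCCCCCC(=O)C1=C([O-])CC[C@H](O)C1=O | intermediate
8 | (4S)-4-hydroxy-2-octadecanoylcyclohexane-1,3-dione, written as its enol (6S)-3,6-dihydroxy-2-octadecanoylcyclohex-2-en-1-one | CCCCCCCCCCCCCCCCCC(=O)C1=C(O)CC[C@H](O)C1=O | target

Total step count: 4. Longest linear sequence: 4 steps (1 → 2 → 3 → 5 → 8); octadecanal 4 enters in step 3.

**Steps most likely to fail**

Step 4. The stabilized diketonate may add too slowly across the lactone ring, because the bridged tetrahedral intermediate is strained and reverts readily. Prolonged exposure to base would then leave room for epimerization at C4 or intermolecular condensation. The fallback sets out from 5 and comes back at 8, and it takes the lactone out of play before the ring closure. K2CO3 in MeOH at 0 °C should open 5 to methyl (4S)-4-hydroxy-5,7-dioxotetracosanoate F1. This is silylated at once (TBSCl, imidazole, DMF) to methyl (4S)-4-[(tert-butyldimethylsilyl)oxy]-5,7-dioxotetracosanoate F2. An ordinary 6-exo-trig Dieckmann closure of this open-chain 5,7-dioxo ester (KOt-Bu, THF, rt), through an unstrained monocyclic tetrahedral intermediate, should give (4S)-4-[(tert-butyldimethylsilyl)oxy]-2-octadecanoylcyclohexane-1,3-dione F3. Aqueous HF in MeCN should then free 8.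

Step 3. The acyl-deactivated diazo carbon may add sluggishly to the aldehyde, and alkyl migration or epoxide formation may compete with the hydride shift. The fallback sets out from 2 and comes back at 5. Commercial 2-nonadecanone (CC(=O)CCCCCCCCCCCCCCCCC) is deprotonated on the methyl side with LiN(i-Pr)2 (THF, −78 °C) to lithium nonadec-1-en-2-olate F4 (2 equiv). Addition of 2 at −78 °C should acylate the enolate carbon in a crossed Claisen-type C-acylation, the acid chloride reacting far faster than the lactone. The second equivalent of F4 takes up the acidic proton of the product to give lithium 1-oxo-1-[(2S)-5-oxooxolan-2-yl]icos-2-en-3-olate F5, which also guards the stereocenter. Work-up with 1 M HCl should release 5.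

Step 2. Stereochemical integrity may be lost through ketene formation from the α-oxygenated acid chloride, and adventitious HCl may capture the diazoketone. The fallback sets out from 1 and comes back at 5, avoiding both the acid chloride and the diazoalkane. Activation of 1 with 1,1'-carbonyldiimidazole (THF, rt) should give (5S)-5-(imidazole-1-carbonyl)oxolan-2-one F6. Masamune–Brooks homologation with KO2CCH2CO2t-Bu, MgCl2 and Et3N should give tert-butyl 3-oxo-3-[(2S)-5-oxooxolan-2-yl]propanoate F7. C-acylation of its magnesium chelate with octadecanoyl chloride (CCCCCCCCCCCCCCCCCC(Cl)=O; MgCl2, pyridine, CH2Cl2) should give tert-butyl 3-oxo-2-[(2S)-5-oxooxolane-2-carbonyl]icosanoate F8. CF3CO2H in CH2Cl2 should cleave the tert-butyl ester to 3-oxo-2-[(2S)-5-oxooxolane-2-carbonyl]icosanoic acid F9, which should lose CO2 to give 5.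

**Further compounds**
F1 | step 4 | methyl (4S)-4-hydroxy-5,7-dioxotetracosanoate | COC(=O)CC[C@H](O)C(=O)CC(=O)CCCCCCCCCCCCCCCCC
F2 | step 4 | methyl (4S)-4-[(tert-butyldimethylsilyl)oxy]-5,7-dioxotetracosanoate | COC(=O)CC[C@H](O[Si](C)(C)C(C)(C)C)C(=O)CC(=O)CCCCCCCCCCCCCCCCC
F3 | step 4 | (4S)-4-[(tert-butyldimethylsilyl)oxy]-2-octadecanoylcyclohexane-1,3-dione (enol form) | CCCCCCCCCCCCCCCCCC(=O)C1=C(O)CC[C@H](O[Si](C)(C)C(C)(C)C)C1=O
F4 | step 3 | lithium nonadec-1-en-2-olate | [Li+].[O-]C(=C)CCCCCCCCCCCCCCCCC
F5 | step 3 | lithium 1-oxo-1-[(2S)-5-oxooxolan-2-yl]icos-2-en-3-olate | [Li+].O=C1CC[C@H](O1)C(=O)C=C([O-])CCCCCCCCCCCCCCCCC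
F6 | step 2 | (5S)-5-(imidazole-1-carbonyl)oxolan-2-one | O=C1CC[C@H](O1)C(=O)n1ccnc1
F7 | step 2 | tert-butyl 3-oxo-3-[(2S)-5-oxooxolan-2-yl]propanoate | O=C1CC[C@H](O1)C(=O)CC(=O)OC(C)(C)C
F8 | step 2 | tert-butyl 3-oxo-2-[(2S)-5-oxooxolane-2-carbonyl]icosanoate | O=C1CC[C@H](O1)C(=O)C(C(=O)OC(C)(C)C)C(=O)CCCCCCCCCCCCCCCCC
F9 | step 2 | 3-oxo-2-[(2S)-5-oxooxolane-2-carbonyl]icosanoic acid | O=C1CC[C@H](O1)C(=O)C(C(=O)O)C(=O)CCCCCCCCCCCCCCCCC
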